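**Abbreviations.** MOM = methoxymethyl; TBS = tert-butyldimethylsilyl; TIPS = tri(propan-2-yl)silyl; prenyl = 3-methylbut-2-enyl; Ar1 = 2,4-bis(methoxymethoxy)-3-prenylphenyl; Ar2 = 2,4-bis(methoxymethoxy)phenyl. Cyclohexene locants: C1 carries the exocyclic carbon C7, C2 is the substituted alkene carbon, C3 is =CH, C4 carries the methyl group, C6 carries the aryl group. Flavone locants are the usual ones (O1, C2, C3, C4, C4a, C5–C8, C8a; rings A, C, B).

## Analysis of the target

The target is a cyclohex-2-ene carrying four groups: on C1 a 2,4-dihydroxy-3-prenylbenzoyl group (ketone carbon C7), on the alkene carbon C2 the C8 carbon of a 5,7-dihydroxy-3-prenyl-2-(2,4-dihydroxyphenyl)chromen-4-one, on C4 a methyl group and on C6 a 2,4-dihydroxyphenyl group. There are three stereocentres, C1 (R), C4 (S) and C6 (S): the C1 aroyl group is trans to the C6 aryl group, and the C4 methyl group is trans to the C6 aryl group and cis to the aroyl group. This is the pattern left by conjugate addition to a 5-methylcyclohex-2-enone anti to the methyl group followed by enolate trapping anti to the new aryl group, and the C4 configuration corresponds to the S enantiomer of that enone. The sensitive groups are two prenyl groups next to phenols (chroman formation under protic or strong Lewis acid, and no hydrogenolysis possible) and six oxidisable phenols. C1–H is both α to the C7 ketone and allylic, so base or hot acid can epimerise C1 or pull the C2=C3 bond into conjugation. The hard bond is C2–C8: it joins a trisubstituted alkene carbon with a fully substituted neighbour (C1) to an arene carbon flanked by two oxygens, and C6 and C8 of a 5,7-dioxygenated flavone are electronically almost alike. The strategy rests on ring A: C8 lies between the oxygenated C7 and C8a and para to the C5 oxygen, which is the 2-substituted 5-alkoxyresorcinol pattern that a 3-alkoxy vinylketene and a 1-siloxyalkyne deliver. Ring A can therefore be grown on C2 from an alkyne already bonded to it.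

## Retrosynthetic reasoning

**48 ⇐ 47 ⇐ 46 (ether C–O bonds only).** The last two operations only remove ethers. 48 comes from 47 by acid methanolysis of five acetal ethers. 47 comes from 46 by magnesium-chelate-assisted loss of the ethyl ether on O5 and of the acetal ether ortho to the C7 ketone. Acetal ethers are chosen because they can be taken off beside prenyl groups. The ethyl ether is what the ring synthesis leaves on O5, and its peri relation to the C4 carbonyl makes it selectively removable. Stronger halide Lewis acids are avoided: they would strip every acetal ether in the same flask and expose prenyl groups beside free phenols to cationic ring closure.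

**46 ⇐ 45 ⇐ 44 (C7 oxidation state).** The C7 ketone is unveiled only at 46; in 44 it is a silyl-protected carbinol. While C7 is sp3, C1–H is not acidic, so no enolate step can epimerise C1 or move the C2=C3 bond. It also means the ring ketone of 17 can be enolised in one direction only.

**44 ⇐ 42 ⇐ 36 + 40 (ring C: O1–C2 and C2–C3).** The pyranone is cut at O1–C2 (cyclodehydration) and at C2–C3 (acylation of a ketone enolate by 40). The prenyl group on C3 is carried in with the side chain of 36, which avoids a late C-prenylation with its O- versus C-alkylation problem. 40 is three steps from 37.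

**36 ⇐ 35 ⇐ 32 ⇐ 30 (C4–C3 and C4a–C4).** The acyl chain is cut at C3–C4 (addition of Grignard reagent 34 to aldehyde 32, then oxidation) and at C4a–C4 (ortho-formylation of 30). A direct Friedel–Crafts acylation is not used because six acetal ethers would not survive its Lewis acid. The magnesium-phenoxide formylation is base-mediated and goes only ortho to the single free hydroxyl of 30, and the only open ortho position is C4a. The silyl ether of 30 is kept as protection for O7.

**30 ⇐ 23 + 25 (ring A: C8–C8a and C6–C7).** This is the key disconnection. Ring A is taken apart into the four carbons of 25 and the two alkyne carbons of 23. Cutting here removes the need to make the hindered C2–C8 bond by coupling, because that bond already exists in 23 as an unhindered alkene–alkyne bond. It also delivers O8a free and O7 silylated. The forward step must control the orientation of the ketene–alkyne cycloaddition and tolerate the full protected core.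

**23 ⇐ 20 ⇐ 19 ⇐ 17 (the two alkyne carbons).** 23 comes from ester 20 by one-carbon homologation to the ynolate and O-silylation. 20 comes from enol triflate 19 by carbonylation, and 19 from ketone 17 by kinetic enolisation toward the methylene group. These are three standard steps, so the risk sits in the benzannulation and not in reaching its precursor.

**17 ⇐ 16 ⇐ 13 + 14 + 8 (C6–aryl and C1–C7).** Both bonds are made in one flask by conjugate addition of 14 (from 2) to 13 and aldol capture by 8. The C5 methyl group of 13 controls C6, and C6 controls C1. This fixes all three stereocentres of the target at the outset.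

**13 ⇐ 9; 8 ⇐ 3; 2 ⇐ 1; 25 ⇐ 24.** 13 is the degradation product of 9, which supplies C4 in the S configuration. 8 is built from 3 by two directed metalations, because the carbon between the two oxygens is best addressed before the formyl group exists. 2 is the protected form of 1. 25 is one cycloaddition from 24.

## Alternatives that were turned down

**Alternative 1:** The disconnection is C6–aryl and C1–C7, with the three-component coupling as the centre of the plan. The key step is copper-catalysed addition of 14 to 13 and aldol capture by 8, giving ketol A1 (identical with 16). In its favour, one flask sets C6 and C1 relative to the pool-derived C4 with predictable anti selectivity, from cheap materials. On stereocontrol it is as strong as the chosen route, which in fact adopts this coupling as step 8. Against it, the plan does not address the C2–C8 bond. Its natural continuation is cross-coupling of the derived enol triflate (19 below) with an 8-metalated flavone such as boronate A2. That coupling would have to join a carbon beside the substituted C1 to an aryl carbon between two oxygens. A2 itself requires C8-selective metalation of a ring whose C6 is equally reactive, and 2,6-dioxygenated arylboron compounds protodeboronate readily. If the coupling worked, alternative 1 would be several steps shorter and more convergent. The chosen strategy spends those steps to replace the coupling with a ring synthesis that has no C6/C8 ambiguity.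

**Alternative 2:** The disconnection is C1–C6 and C3–C4 of the cyclohexene. Under a secondary-amine organocatalyst, the central carbon of aroylacetone A3 adds to the β-carbon of cinnamaldehyde A4, and the methyl ketone carbon then condenses onto the aldehyde carbon to give cyclohexenone A5. In its favour, the enantiocontrol is catalytic and either enantiomer is accessible. The C7 ketone is at the right oxidation level from the start, which saves the protection, deprotection and oxidation of the carbinol. On these points it is stronger than the chosen route. Against it, A5 lacks the C4 methyl group. Adding it by conjugate addition meets the acidic C1–H of the 1,3-dicarbonyl first, and the resulting enolate shuts down the enone. Converting the ring carbonyl into a C2=C3 enol triflate is opposed by enolisation toward C1, which would put the double bond at C1=C2 and erase the C1 stereocentre. C4 would depend on 1,3-induction from C6 across a flattened ring. The chosen route has C4 from the start, a masked C7 that allows enolisation only toward C3, and a solution for ring A, which alternative 2 does not provide.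

**Alternative 3:** The disconnection is C1'–C2' and C5'–C6' of the prenylresorcinol ketone ring. Ethynyl ketone A6 reacts with the 2-prenyl 1,3-bis(silyloxy) diene A7 in a [4+2] cycloaddition and aromatises to A8. In its favour, the polarities of ynone and diene match, and the aroyl ring is delivered regiospecifically with free hydroxyls, without protecting groups on that ring and without the carbinol detour. On protecting-group economy for that ring it is stronger. Against it, the ring synthesis is spent on the one arene that is easy to make (8 is three steps from 3). The cycloaddition comes last, on a substrate A6 that already contains the complete flavone, so the C2–C8 problem must have been solved first by other means. A6 has C1–H α to an ynone and allylic, so it is prone to epimerisation and double-bond migration. A7 is a hindered, hydrolytically labile diene. The chosen strategy uses its ring synthesis where ordinary coupling fails.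

Key step: step 14

## Remarks before the steps

- The target's C4 configuration requires (S)-5-methylcyclohex-2-enone, so (S)-(−)-pulegone is the chiral-pool source; the commoner (R)-(+)-enantiomer would give the mirror-image series.
- C7 formed in step 8 is carried as a mixture of epimers until step 24. The transient centres in 10, 11, 12, 27, 35, 42 and 43 are likewise undefined and are erased later.
- In the names, "core–Y" means the cyclohex-2-ene with CH(OTBS)Ar1 on C1, Y on C2, methyl on C4 and Ar2 on C6, in the configuration of the target (C1 substituent and C4 methyl on one face, C6 aryl on the other).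

## Steps

Step 1
Reactants: 1 4-bromobenzene-1,3-diol
Product: 2 1-bromo-2,4-bis(methoxymethoxy)benzene
Conditions: MOMCl, i-Pr2NEt, CH2Cl2, 0 °C → rt
Reagents that add atoms: chloromethyl methyl ether, COCCl
Why: Williamson-type O-alkylation of both phenols; the acetal ethers survive the organometallic, basic and thermal steps and leave at the end under acid mild enough for prenyl groups.

Step 2
Reactants: 3 benzene-1,3-diol
Product: 4 1,3-bis(methoxymethoxy)benzene
Conditions: MOMCl, i-Pr2NEt, CH2Cl2, 0 °C → rt
Reagents that add atoms: chloromethyl methyl ether, COCCl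
Why: The same O-alkylation; the two acetal ethers then act as directing groups for both metalations that follow.

Step 3
Reactants: 4 1,3-bis(methoxymethoxy)benzene
Product: 6 1,3-bis(methoxymethoxy)-2-(3-methylbut-2-enyl)benzene, via aryllithium 5 (not isolated)
Conditions: n-BuLi, THF, 0 °C → rt; CuBr·SMe2 (10 mol%), prenyl bromide, −78 °C → rt
Reagents that add atoms: 1-bromo-3-methylbut-2-ene, CC(C)=CCBr
Why: Directed ortho metalation at the carbon flanked by both acetal oxygens, then copper-mediated substitution at the primary carbon of the allylic bromide without allylic transposition.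

Step 4
Reactants: 6 1,3-bis(methoxymethoxy)-2-(3-methylbut-2-enyl)benzene
Product: 8 2,4-bis(methoxymethoxy)-3-(3-methylbut-2-enyl)benzaldehyde, via aryllithium 7 (not isolated)
Conditions: n-BuLi, TMEDA, THF, −78 → 0 °C; DMF, −78 °C → rt; aq NH4Cl
Reagents that add atoms: N,N-dimethylformamide, CN(C)C=O
Why: Second directed ortho metalation beside one acetal ether (the two open ortho positions are equivalent) and formylation of the aryllithium.

Step 5
Reactants: 9 (S)-(−)-pulegone
Product: 10 (S)-pulegone oxide
Conditions: H2O2 (30% aq), NaOH, MeOH, 0 °C → rt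
Reagents that add atoms: hydrogen peroxide, OO
Why: Weitz–Scheffer nucleophilic epoxidation of the enone; the new spiro centre is destroyed in step 6, so its configuration is irrelevant.

Step 6
Reactants: 10 (S)-pulegone oxide
Product: 11 (5S)-5-methyl-2-(phenylsulfanyl)cyclohexanone
Conditions: PhSNa, THF, reflux; H2O
Reagents that add atoms: sodium benzenethiolate, [Na+].[S-]c1ccccc1
Why: The thiolate opens the epoxide at the ring carbon α to the ketone, and the tertiary alkoxide then loses acetone by retro-aldol cleavage; the C5 stereocentre is not involved.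

Step 7
Reactants: 11 (5S)-5-methyl-2-(phenylsulfanyl)cyclohexanone
Product: 13 (S)-5-methylcyclohex-2-en-1-one, via sulfoxide 12 (not isolated)
Conditions: mCPBA (1.0 equiv), CH2Cl2, −78 °C; then CaCO3, toluene, 80 °C
Reagents that add atoms: none
Why: S-oxidation and thermal syn-elimination of the sulfoxide; only C3 carries β-hydrogens, so the double bond forms in conjugation, and the methyl stereocentre has the S configuration needed for C4 of the target.

Step 8
Reactants: 2 1-bromo-2,4-bis(methoxymethoxy)benzene; 13 (S)-5-methylcyclohex-2-en-1-one; 8 2,4-bis(methoxymethoxy)-3-(3-methylbut-2-enyl)benzaldehyde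
Product: 16 (2S,3S,5S)-2-[Ar1-CH(OH)]-3-Ar2-5-methylcyclohexanone (C7 epimers), via aryl Grignard reagent 14 (not isolated), via bromomagnesium enolate 15 (not isolated)
Conditions: 2, Mg, LiCl, THF, rt; then CuBr·SMe2 (10 mol%), 13, THF, −78 → −40 °C; then 8, −78 °C; aq NH4Cl
Reagents that add atoms: none
Why: Tandem copper-catalysed conjugate addition–aldol reaction; the aryl group adds axially anti to the C5 methyl group (3,5-trans), and the magnesium enolate then attacks the aldehyde through C2 anti to the new C3 aryl group (2,3-trans); the carbinol configuration is not controlled and not needed.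

Step 9
Reactants: 16 (2S,3S,5S)-2-[Ar1-CH(OH)]-3-Ar2-5-methylcyclohexanone
Product: 17 tert-butyldimethylsilyl ether of 16
Conditions: TBSOTf, 2,6-lutidine, CH2Cl2, −78 °C
Reagents that add atoms: tert-butyldimethylsilyl trifluoromethanesulfonate, CC(C)(C)[Si](C)(C)OS(=O)(=O)C(F)(F)F
Why: Silylation of the hindered secondary alcohol with a silyl triflate and a non-nucleophilic base, cold enough to avoid retro-aldol cleavage; the ether keeps C7 sp3 until step 23.

Step 10
Reactants: 17 tert-butyldimethylsilyl ether of 16
Product: 19 core–OSO2CF3 (enol triflate), via potassium enolate 18 (not isolated)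
Conditions: KHMDS, THF, −78 °C; PhNTf2, −78 → 0 °C; aq NH4Cl
Reagents that add atoms: N-phenylbis(trifluoromethanesulfonimide), O=S(=O)(N(c1ccccc1)S(=O)(=O)C(F)(F)F)C(F)(F)F
Why: Kinetic deprotonation at the open methylene group rather than at the hindered methine C1 gives one enolate; O-triflation fixes the C2=C3 double bond and leaves C1 untouched.

Step 11
Reactants: 19 core–OSO2CF3
Product: 20 core–CO2CH3 (methyl ester)
Conditions: Pd(OAc)2 (5 mol%), dppp, CO (1 atm), MeOH, Et3N, DMF, 60 °C
Reagents that add atoms: carbon monoxide, [C-]#[O+]; methanol, CO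
Why: Palladium-catalysed alkoxycarbonylation of an enol triflate: oxidative addition to zerovalent palladium, CO insertion and methanolysis of the acylpalladium species.

Step 12
Reactants: 20 core–CO2CH3
Product: 23 core–C≡C–OTIPS (siloxyalkyne), via dibromomethyl ketone 21 (not isolated), via lithium ynolate 22 (not isolated)
Conditions: CH2Br2, LiTMP, THF, −78 °C; 20; LiHMDS; n-BuLi, −78 °C → rt; then i-Pr3SiCl, −78 °C → rt
Reagents that add atoms: dibromomethane, BrCBr; chlorotri(propan-2-yl)silane, CC(C)[Si](Cl)(C(C)C)C(C)C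
Why: Kowalski ester homologation: LiCHBr2 adds to the ester, bromine–lithium exchange on the dibromo enolate triggers a 1,2-shift of the cyclohexenyl group to give the ynolate, and the bulky silyl chloride captures it on oxygen.

Step 13
Reactants: 24 ethoxyacetylene
Product: 25 3-ethoxycyclobut-2-enone
Conditions: ketene (gas, from pyrolysis of acetone), CH2Cl2, −20 → 0 °C
Reagents that add atoms: ketene, C=C=O
Why: [2+2] cycloaddition of ketene with the electron-rich ynol ether; the alkyne carbon remote from oxygen bonds to the ketene carbonyl carbon, giving the 3-alkoxycyclobutenone.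

Step 14
Reactants: 23 core–C≡C–OTIPS; 25 3-ethoxycyclobut-2-enone
Product: 30 2-(core)-5-ethoxy-3-(triisopropylsilyloxy)phenol, via vinylketene 26 (not isolated), via 4-vinylcyclobutenone 27 (not isolated), via dienylketene 28 (not isolated), via cyclohexa-2,4-dienone 29 (not isolated)
Conditions: 25 (1.5 equiv), toluene, 80 → 110 °C, sealed vessel
Reagents that add atoms: none
Why: Danheiser benzannulation of a cyclobutenone with a siloxyalkyne. Four-electron electrocyclic opening of 25 gives vinylketene 26, whose ketene carbon is attacked by the alkyne carbon of 23 remote from oxygen (the one bonded to cyclohexene C2), so the [2+2] cycloaddition forms C8–C8a and C6–C7 and gives 27. Opening of the strained four-membered ring of 27 gives dienylketene 28, and ring A is closed by a thermal six-electron disrotatory electrocyclisation between the ketene carbon and the terminal methylene carbon, giving 29, which tautomerises to phenol 30. No stereocentre is created: the sp3 carbon of 27 is transient, and the three core stereocentres carry no acidic hydrogen. The step needs the regiochemistry of the ketene–alkyne cycloaddition, which the polarisation of the ynol ether secures, placing the cyclohexenyl group between the two oxygens and the ethoxy group para to it. It also needs selectivity for the alkyne over the prenyl and ring alkenes, which the much higher nucleophilicity of the siloxyalkyne toward a ketene secures. The ketene oxygen emerges as the only free hydroxyl (future O1) and the alkyne oxygen as the silyl ether (future O7), so the two oxygens flanking C8 are differentiated without a further step.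

Step 15
Reactants: 30 2-(core)-5-ethoxy-3-(triisopropylsilyloxy)phenol
Product: 32 3-(core)-6-ethoxy-2-hydroxy-4-(triisopropylsilyloxy)benzaldehyde, via hydroxymethylphenol 31 (not isolated)
Conditions: MgCl2, Et3N, (CH2O)n, THF, 65 °C
Reagents that add atoms: paraformaldehyde (as formaldehyde), C=O
Why: Magnesium-phenoxide-directed ortho-formylation (Casnati–Skattebøl type): the single free hydroxyl delivers formaldehyde to its only open ortho position (C4a), and a second formaldehyde oxidises the hydroxymethyl intermediate; no acid is involved, so acetal and silyl ethers persist.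

Step 16
Reactants: 32 3-(core)-6-ethoxy-2-hydroxy-4-(triisopropylsilyloxy)benzaldehyde; 33 5-bromo-2-methylpent-2-ene
Product: 35 1-[3-(core)-6-ethoxy-2-hydroxy-4-(triisopropylsilyloxy)phenyl]-5-methylhex-4-en-1-ol, via homoprenyl Grignard reagent 34 (not isolated)
Conditions: 33, Mg, THF, rt; then 32 (3 equiv of 34), THF, −20 → 0 °C; aq NH4Cl
Reagents that add atoms: none
Why: Grignard addition to the salicylaldehyde after deprotonation of the chelated phenol; the chain carries the future C3 and its prenyl group; the electron-rich carbinol is taken on without delay.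

Step 17
Reactants: 35 1-[3-(core)-6-ethoxy-2-hydroxy-4-(triisopropylsilyloxy)phenyl]-5-methylhex-4-en-1-ol
Product: 36 1-[3-(core)-6-ethoxy-2-hydroxy-4-(triisopropylsilyloxy)phenyl]-5-methylhex-4-en-1-one
Conditions: MnO2, CH2Cl2, rt
Reagents that add atoms: none
Why: Neutral, selective oxidation of the benzylic alcohol to the ortho-hydroxyaryl ketone; the silyl-protected carbinol C7 and the alkenes are inert.

Step 18
Reactants: 37 2,4-dihydroxybenzaldehyde
Product: 38 2,4-bis(methoxymethoxy)benzaldehyde
Conditions: NaH, MOMCl, DMF, 0 °C → rt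
Reagents that add atoms: chloromethyl methyl ether, COCCl
Why: O-alkylation of both phenoxides; the strong base is needed for the hydrogen-bonded ortho hydroxyl.

Step 19
Reactants: 38 2,4-bis(methoxymethoxy)benzaldehyde
Product: 39 2,4-bis(methoxymethoxy)benzoic acid
Conditions: NaClO2, NaH2PO4, 2-methylbut-2-ene, t-BuOH–H2O, rt
Reagents that add atoms: sodium chlorite, [Na+].[O-]Cl=O
Why: Pinnick oxidation; the buffered medium is mild enough for the acetal ethers.

Step 20
Reactants: 39 2,4-bis(methoxymethoxy)benzoic acid
Product: 40 2,4-bis(methoxymethoxy)benzoyl chloride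
Conditions: 1-chloro-N,N,2-trimethylprop-1-en-1-amine, CH2Cl2, 0 °C → rt; used crude
Reagents that add atoms: 1-chloro-N,N,2-trimethylprop-1-en-1-amine (Ghosez reagent), CC(C)=C(Cl)N(C)C
Why: Acid chloride formation under neutral conditions; no hydrogen chloride is released, so the ortho acetal ether survives.

Step 21
Reactants: 36 1-[3-(core)-6-ethoxy-2-hydroxy-4-(triisopropylsilyloxy)phenyl]-5-methylhex-4-en-1-one; 40 2,4-bis(methoxymethoxy)benzoyl chloride
Product: 42 1-[3-(core)-6-ethoxy-2-hydroxy-4-(triisopropylsilyloxy)phenyl]-3-Ar2-2-(3-methylbut-2-enyl)propane-1,3-dione, via dilithium phenoxide enolate 41 (not isolated)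
Conditions: LiHMDS (3.5 equiv), THF, −78 °C; 40, −78 → 0 °C; aq NH4Cl
Reagents that add atoms: none
Why: Direct form of the Baker–Venkataraman diketone synthesis: the dianion is acylated at the enolate carbon, and any O-aroylated phenol would rearrange to the same diketone under the excess base.

Step 22
Reactants: 42 1-[3-(core)-6-ethoxy-2-hydroxy-4-(triisopropylsilyloxy)phenyl]-3-Ar2-2-(3-methylbut-2-enyl)propane-1,3-dione
Product: 44 8-(core)-5-ethoxy-2-Ar2-3-(3-methylbut-2-enyl)-7-(triisopropylsilyloxy)chromen-4-one, via hemiketal 43 (not isolated)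
Conditions: PPTS (0.2 equiv), 4 Å molecular sieves, toluene, 60 °C
Reagents that add atoms: none
Why: Acid-catalysed cyclodehydration: the phenol adds to the ring B ketone to give hemiketal 43, which loses water through an oxocarbenium ion stabilised by the oxygenated ring B; a weak pyridinium acid in an aprotic solvent spares acetal and silyl ethers.

Step 23
Reactants: 44 8-(core)-5-ethoxy-2-Ar2-3-(3-methylbut-2-enyl)-7-(triisopropylsilyloxy)chromen-4-one
Product: 45 5-ethoxy-7-hydroxyflavone with free C7 carbinol (both silyl groups removed)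
Conditions: TBAF, THF, 0 → 40 °C; aq NH4Cl
Reagents that add atoms: none
Why: Fluoride cleaves the aryl silyl ether at once and the hindered benzylic silyl ether on warming; acetal ethers, alkenes and the flavone are inert to fluoride.

Step 24
Reactants: 45 5-ethoxy-7-hydroxyflavone with free C7 carbinol
Product: 46 5-ethoxy-7-hydroxyflavone C7 ketone (six MOM ethers)
Conditions: Dess–Martin periodinane, NaHCO3, CH2Cl2, 0 °C → rt
Reagents that add atoms: none
Why: Dess–Martin oxidation under buffered, neutral conditions; C1–H becomes α to a carbonyl only here, three steps from the end, and meets neither base nor strong acid afterwards.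

Step 25
Reactants: 46 5-ethoxy-7-hydroxyflavone C7 ketone
Product: 47 5,7-dihydroxyflavone C7 ketone with free aroyl 2-hydroxyl (five MOM ethers)
Conditions: MgI2·OEt2, toluene–Et2O, 60 °C; MeOH; aq Na2S2O3
Reagents that add atoms: none
Why: Chelation-assisted ether cleavage: magnesium bridges the C4 carbonyl and the C5 ether oxygen and iodide removes the ethyl group by SN2; the same chelation at the C7 ketone removes the ortho acetal ether; non-chelated ethers and the prenyl groups are not activated because no protic acid is present.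

Step 26
Reactants: 47 5,7-dihydroxyflavone C7 ketone with free aroyl 2-hydroxyl
Product: 48 CNP0314407.1 (target)
Conditions: HCl (3 M aq), MeOH, rt → 40 °C
Reagents that add atoms: none
Why: Acid-catalysed methanolysis of the five remaining acetal ethers, the usual unmasking of ortho-prenylphenols; low temperature and short contact limit chroman formation and enolisation at C1.

## Compound list

1 | 4-bromobenzene-1,3-diol | Oc1ccc(Br)c(O)c1 | starting material
2 | 1-bromo-2,4-bis(methoxymethoxy)benzene | COCOc1ccc(Br)c(OCOC)c1 | intermediate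
3 | benzene-1,3-diol | Oc1cccc(O)c1 | starting material
4 | 1,3-bis(methoxymethoxy)benzene | COCOc1cccc(OCOC)c1 | intermediate
5 | 2,6-bis(methoxymethoxy)phenyllithium | COCOc1cccc(OCOC)c1[Li] | intermediate (not isolated)
6 | 1,3-bis(methoxymethoxy)-2-(3-methylbut-2-enyl)benzene | COCOc1cccc(OCOC)c1CC=C(C)C | intermediate
7 | 2,4-bis(methoxymethoxy)-3-(3-methylbut-2-enyl)phenyllithium | COCOc1ccc([Li])c(OCOC)c1CC=C(C)C | intermediate (not isolated)
8 | 2,4-bis(methoxymethoxy)-3-(3-methylbut-2-enyl)benzaldehyde | CC(C)=CCc1c(OCOC)ccc(C=O)c1OCOC | intermediate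
9 | (S)-(−)-pulegone | C[C@H]1CCC(=C(C)C)C(=O)C1 | starting material
10 | (S)-pulegone oxide (spiro epoxide, mixture at the spiro carbon) | C[C@H]1CCC2(OC2(C)C)C(=O)C1 | intermediate
11 | (5S)-5-methyl-2-(phenylsulfanyl)cyclohexanone (C2 epimers) | C[C@H]1CCC(Sc2ccccc2)C(=O)C1 | intermediate
12 | (5S)-5-methyl-2-(phenylsulfinyl)cyclohexanone | C[C@H]1CCC(S(=O)c2ccccc2)C(=O)C1 | intermediate (not isolated)
13 | (S)-5-methylcyclohex-2-en-1-one | C[C@H]1CC=CC(=O)C1 | intermediate
14 | [2,4-bis(methoxymethoxy)phenyl]magnesium bromide | COCOc1ccc([Mg]Br)c(OCOC)c1 | intermediate (not isolated)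
15 | bromomagnesium (3S,5S)-3-Ar2-5-methylcyclohex-1-en-1-olate | Br[Mg]OC1=C[C@@H](c2ccc(OCOC)cc2OCOC)C[C@H](C)C1 | intermediate (not isolated)
16 | (2S,3S,5S)-2-[Ar1-CH(OH)]-3-Ar2-5-methylcyclohexanone (C7 epimers) | CC(C)=CCc1c(OCOC)ccc(C(O)[C@H]2C(=O)C[C@@H](C)C[C@@H]2c2ccc(OCOC)cc2OCOC)c1OCOC | intermediate
17 | tert-butyldimethylsilyl ether of 16 | CC(C)=CCc1c(OCOC)ccc(C(O[Si](C)(C)C(C)(C)C)[C@H]2C(=O)C[C@@H](C)C[C@@H]2c2ccc(OCOC)cc2OCOC)c1OCOC | intermediate
18 | potassium enolate of 17 (enolised toward the methylene group) | CC(C)=CCc1c(OCOC)ccc(C(O[Si](C)(C)C(C)(C)C)[C@H]2C(O[K])=C[C@@H](C)C[C@@H]2c2ccc(OCOC)cc2OCOC)c1OCOC | intermediate (not isolated)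
19 | core–OSO2CF3 (enol triflate) | CC(C)=CCc1c(OCOC)ccc(C(O[Si](C)(C)C(C)(C)C)[C@H]2C(OS(=O)(=O)C(F)(F)F)=C[C@@H](C)C[C@@H]2c2ccc(OCOC)cc2OCOC)c1OCOC | intermediate
20 | core–CO2CH3 (methyl ester) | CC(C)=CCc1c(OCOC)ccc(C(O[Si](C)(C)C(C)(C)C)[C@H]2C(C(=O)OC)=C[C@@H](C)C[C@@H]2c2ccc(OCOC)cc2OCOC)c1OCOC | intermediate
21 | core–C(=O)CHBr2 (dibromomethyl ketone) | CC(C)=CCc1c(OCOC)ccc(C(O[Si](C)(C)C(C)(C)C)[C@H]2C(C(=O)C(Br)Br)=C[C@@H](C)C[C@@H]2c2ccc(OCOC)cc2OCOC)c1OCOC | intermediate (not isolated)
22 | core–C≡C–OLi (lithium ynolate) | CC(C)=CCc1c(OCOC)ccc(C(O[Si](C)(C)C(C)(C)C)[C@H]2C(C#CO[Li])=C[C@@H](C)C[C@@H]2c2ccc(OCOC)cc2OCOC)c1OCOC | intermediate (not isolated)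
23 | core–C≡C–OTIPS (siloxyalkyne, precursor of the key step) | CC(C)=CCc1c(OCOC)ccc(C(O[Si](C)(C)C(C)(C)C)[C@H]2C(C#CO[Si](C(C)C)(C(C)C)C(C)C)=C[C@@H](C)C[C@@H]2c2ccc(OCOC)cc2OCOC)c1OCOC | intermediate
24 | ethoxyacetylene | C#COCC | starting material
25 | 3-ethoxycyclobut-2-enone | CCOC1=CC(=O)C1 | intermediate
26 | 3-ethoxybuta-1,3-dien-1-one (vinylketene) | C=C(OCC)C=C=O | intermediate (not isolated)
27 | 2-(core)-4-(1-ethoxyvinyl)-3-(triisopropylsilyloxy)cyclobut-2-enone | CC(C)=CCc1c(OCOC)ccc(C(O[Si](C)(C)C(C)(C)C)[C@H]2C(C3=C(O[Si](C(C)C)(C(C)C)C(C)C)C(C(=C)OCC)C3=O)=C[C@@H](C)C[C@@H]2c2ccc(OCOC)cc2OCOC)c1OCOC | intermediate (not isolated)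
28 | dienylketene: 2-(core)-5-ethoxy-3-(triisopropylsilyloxy)hexa-1,3,5-trien-1-one (3E) | CC(C)=CCc1c(OCOC)ccc(C(O[Si](C)(C)C(C)(C)C)[C@H]2C(C(=C=O)/C(O[Si](C(C)C)(C(C)C)C(C)C)=C\C(OCC)=C)=C[C@@H](C)C[C@@H]2c2ccc(OCOC)cc2OCOC)c1OCOC | intermediate (not isolated)
29 | 2-(core)-5-ethoxy-3-(triisopropylsilyloxy)cyclohexa-2,4-dienone | CC(C)=CCc1c(OCOC)ccc(C(O[Si](C)(C)C(C)(C)C)[C@H]2C(C3=C(O[Si](C(C)C)(C(C)C)C(C)C)C=C(OCC)CC3=O)=C[C@@H](C)C[C@@H]2c2ccc(OCOC)cc2OCOC)c1OCOC | intermediate (not isolated)
30 | 2-(core)-5-ethoxy-3-(triisopropylsilyloxy)phenol (product of the key step) | CC(C)=CCc1c(OCOC)ccc(C(O[Si](C)(C)C(C)(C)C)[C@H]2C(c3c(O)cc(OCC)cc3O[Si](C(C)C)(C(C)C)C(C)C)=C[C@@H](C)C[C@@H]2c2ccc(OCOC)cc2OCOC)c1OCOC | intermediate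
31 | 2-(core)-5-ethoxy-6-(hydroxymethyl)-3-(triisopropylsilyloxy)phenol | CC(C)=CCc1c(OCOC)ccc(C(O[Si](C)(C)C(C)(C)C)[C@H]2C(c3c(O)c(CO)c(OCC)cc3O[Si](C(C)C)(C(C)C)C(C)C)=C[C@@H](C)C[C@@H]2c2ccc(OCOC)cc2OCOC)c1OCOC | intermediate (not isolated)
32 | 3-(core)-6-ethoxy-2-hydroxy-4-(triisopropylsilyloxy)benzaldehyde | CC(C)=CCc1c(OCOC)ccc(C(O[Si](C)(C)C(C)(C)C)[C@H]2C(c3c(O)c(C=O)c(OCC)cc3O[Si](C(C)C)(C(C)C)C(C)C)=C[C@@H](C)C[C@@H]2c2ccc(OCOC)cc2OCOC)c1OCOC | intermediate
33 | 5-bromo-2-methylpent-2-ene | CC(C)=CCCBr | starting material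
34 | (4-methylpent-3-enyl)magnesium bromide | CC(C)=CCC[Mg]Br | intermediate (not isolated)
35 | 1-[3-(core)-6-ethoxy-2-hydroxy-4-(triisopropylsilyloxy)phenyl]-5-methylhex-4-en-1-ol (carbinol epimers) | CC(C)=CCc1c(OCOC)ccc(C(O[Si](C)(C)C(C)(C)C)[C@H]2C(c3c(O)c(C(O)CCC=C(C)C)c(OCC)cc3O[Si](C(C)C)(C(C)C)C(C)C)=C[C@@H](C)C[C@@H]2c2ccc(OCOC)cc2OCOC)c1OCOC | intermediate
36 | 1-[3-(core)-6-ethoxy-2-hydroxy-4-(triisopropylsilyloxy)phenyl]-5-methylhex-4-en-1-one | CC(C)=CCc1c(OCOC)ccc(C(O[Si](C)(C)C(C)(C)C)[C@H]2C(c3c(O)c(C(=O)CCC=C(C)C)c(OCC)cc3O[Si](C(C)C)(C(C)C)C(C)C)=C[C@@H](C)C[C@@H]2c2ccc(OCOC)cc2OCOC)c1OCOC | intermediate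
37 | 2,4-dihydroxybenzaldehyde | O=Cc1ccc(O)cc1O | starting material
38 | 2,4-bis(methoxymethoxy)benzaldehyde | COCOc1ccc(C=O)c(OCOC)c1 | intermediate
39 | 2,4-bis(methoxymethoxy)benzoic acid | COCOc1ccc(C(=O)O)c(OCOC)c1 | intermediate
40 | 2,4-bis(methoxymethoxy)benzoyl chloride | COCOc1ccc(C(Cl)=O)c(OCOC)c1 | intermediate
41 | dilithium phenoxide enolate of 36 | CC(C)=CCc1c(OCOC)ccc(C(O[Si](C)(C)C(C)(C)C)[C@H]2C(c3c(O[Li])c(C(O[Li])=CCC=C(C)C)c(OCC)cc3O[Si](C(C)C)(C(C)C)C(C)C)=C[C@@H](C)C[C@@H]2c2ccc(OCOC)cc2OCOC)c1OCOC | intermediate (not isolated)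
42 | 1-[3-(core)-6-ethoxy-2-hydroxy-4-(triisopropylsilyloxy)phenyl]-3-Ar2-2-(3-methylbut-2-enyl)propane-1,3-dione | CC(C)=CCc1c(OCOC)ccc(C(O[Si](C)(C)C(C)(C)C)[C@H]2C(c3c(O)c(C(=O)C(CC=C(C)C)C(=O)c4ccc(OCOC)cc4OCOC)c(OCC)cc3O[Si](C(C)C)(C(C)C)C(C)C)=C[C@@H](C)C[C@@H]2c2ccc(OCOC)cc2OCOC)c1OCOC | intermediate
43 | 8-(core)-5-ethoxy-2-hydroxy-2-Ar2-3-(3-methylbut-2-enyl)-7-(triisopropylsilyloxy)chroman-4-one (hemiketal) | CC(C)=CCc1c(OCOC)ccc(C(O[Si](C)(C)C(C)(C)C)[C@H]2C(c3c(O[Si](C(C)C)(C(C)C)C(C)C)cc(OCC)c4c3OC(O)(c5ccc(OCOC)cc5OCOC)C(CC=C(C)C)C4=O)=C[C@@H](C)C[C@@H]2c2ccc(OCOC)cc2OCOC)c1OCOC | intermediate (not isolated)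
44 | 8-(core)-5-ethoxy-2-Ar2-3-(3-methylbut-2-enyl)-7-(triisopropylsilyloxy)chromen-4-one | CC(C)=CCc1c(OCOC)ccc(C(O[Si](C)(C)C(C)(C)C)[C@H]2C(c3c(O[Si](C(C)C)(C(C)C)C(C)C)cc(OCC)c4c(=O)c(CC=C(C)C)c(-c5ccc(OCOC)cc5OCOC)oc34)=C[C@@H](C)C[C@@H]2c2ccc(OCOC)cc2OCOC)c1OCOC | intermediate
45 | 5-ethoxy-7-hydroxyflavone with free C7 carbinol: as 44 with both silyl groups replaced by hydrogen | CC(C)=CCc1c(OCOC)ccc(C(O)[C@H]2C(c3c(O)cc(OCC)c4c(=O)c(CC=C(C)C)c(-c5ccc(OCOC)cc5OCOC)oc34)=C[C@@H](C)C[C@@H]2c2ccc(OCOC)cc2OCOC)c1OCOC | intermediate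
46 | 5-ethoxy-7-hydroxyflavone C7 ketone (six MOM ethers) | CC(C)=CCc1c(OCOC)ccc(C(=O)[C@H]2C(c3c(O)cc(OCC)c4c(=O)c(CC=C(C)C)c(-c5ccc(OCOC)cc5OCOC)oc34)=C[C@@H](C)C[C@@H]2c2ccc(OCOC)cc2OCOC)c1OCOC | intermediate
47 | 5,7-dihydroxyflavone C7 ketone with free aroyl 2-hydroxyl (five MOM ethers) | CC(C)=CCc1c(OCOC)ccc(C(=O)[C@H]2C(c3c(O)cc(O)c4c(=O)c(CC=C(C)C)c(-c5ccc(OCOC)cc5OCOC)oc34)=C[C@@H](C)C[C@@H]2c2ccc(OCOC)cc2OCOC)c1O | intermediate
48 | CNP0314407.1, (1R,4S,6S) in the cyclohexene locants used here | CC(C)=CCc1c(O)ccc(C(=O)[C@H]2C(c3c(O)cc(O)c4c(=O)c(CC=C(C)C)c(-c5ccc(O)cc5O)oc34)=C[C@@H](C)C[C@@H]2c2ccc(O)cc2O)c1O | target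

## Step count and least certain steps

Total: 26 steps. Longest linear sequence: 18 steps from 9 (steps 5–12, 14–17, 21–26).

**Step 14 (key step).** The electrocyclic opening of 25 is slowed by its vinylogous-ester conjugation. The temperature it needs may come close to that at which the silyl group of 23 migrates from oxygen to carbon. A slow cycloaddition also gives 26 time to acylate the phenol of the product. Fallback, from 23 back to 30: the same vinylketene 26 is generated by light at room temperature instead of by heat. 1-Ethoxyvinyllithium (from ethyl vinyl ether and t-BuLi) is acylated with N-methoxy-N-methylacetamide to give 3-ethoxybut-3-en-2-one F1. Trifluoroacetylation (LiHMDS, 2,2,2-trifluoroethyl trifluoroacetate) gives 5-ethoxy-1,1,1-trifluorohex-5-ene-2,4-dione F2. Detrifluoroacetylative diazo transfer (MsN3, Et3N, H2O, MeCN) gives 1-diazo-3-ethoxybut-3-en-2-one F3. Irradiation of F3 with 23 in CH2Cl2 (300 nm, rt) causes photochemical Wolff rearrangement to 26, which is trapped as 27; brief warming to 80 °C then takes 27 to 30.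

**Step 12.** The carbenoid may add in conjugate fashion, or not at all, to the hindered unsaturated ester. Residual amide base may deprotonate C4–H (γ to the ester) and scramble C4. Excess n-BuLi may metalate the carbon between the two acetal ethers of Ar2 on warming. Fallback, from 19 back to 23, without alkyllithium or ester: Sonogashira coupling of 19 with ethynyltrimethylsilane (Pd(PPh3)4, CuI, Et3N) gives core trimethylsilyl enyne F4. K2CO3 in MeOH gives core terminal enyne F5. Deprotonation with LiHMDS and oxidation of the lithium acetylide with lithium tert-butyl peroxide (from t-BuOOH and LiHMDS, THF, −78 → 0 °C) gives ynolate 22, which TIPSOTf silylates to 23.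

**Step 25.** Displacement at an ethyl carbon is slower than at methyl. During prolonged heating the magnesium Lewis acid may enolise the new C7 ketone (epimerisation at C1 or migration of the C2=C3 bond), or close a freed phenol onto the neighbouring prenyl group. Fallback, from 44 to 48: the ethyl group is removed before C1–H is acidic, and by a nucleophile instead of a Lewis acid. 44 is heated with NaSEt in DMF (about 110 °C); SN2 attack at the ethyl carbon and loss of the aryl silyl group give 5,7-dihydroxyflavone tert-butyldimethylsilyl ether F6. TBAF gives 5,7-dihydroxyflavone carbinol F7, Dess–Martin oxidation gives 5,7-dihydroxyflavone C7 ketone F8 (six MOM ethers), and the acid methanolysis of step 26 applied to F8 gives 48.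

**Step 8.** The aldehyde is flanked by an acetal ether, so the aldol capture may be slow. Slow capture leaves time for proton transfer to the enolate, retro-aldol cleavage on warming, and addition of unconsumed Grignard reagent to the aldehyde. Fallback, from 13 back to 16, in two separate operations: conjugate addition of 14 to 13 with CuBr·SMe2 and Me3SiCl gives (3S,5S)-3-Ar2-5-methyl-1-(trimethylsilyloxy)cyclohexene F9, which is isolated. MeLi regenerates the lithium enolate, ZnCl2 converts it into the zinc enolate, and 8 is added at −78 °C to give 16.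

## Further compounds

F1 | step 14 | 3-ethoxybut-3-en-2-one | C=C(OCC)C(C)=O
F2 | step 14 | 5-ethoxy-1,1,1-trifluorohex-5-ene-2,4-dione | C=C(OCC)C(=O)CC(=O)C(F)(F)F
F3 | step 14 | 1-diazo-3-ethoxybut-3-en-2-one | C=C(OCC)C(=O)C=[N+]=[N-]
F4 | step 12 | core–C≡C–Si(CH3)3 (trimethylsilyl enyne) | CC(C)=CCc1c(OCOC)ccc(C(O[Si](C)(C)C(C)(C)C)[C@H]2C(C#C[Si](C)(C)C)=C[C@@H](C)C[C@@H]2c2ccc(OCOC)cc2OCOC)c1OCOC
F5 | step 12 | core–C≡CH (terminal enyne) | CC(C)=CCc1c(OCOC)ccc(C(O[Si](C)(C)C(C)(C)C)[C@H]2C(C#C)=C[C@@H](C)C[C@@H]2c2ccc(OCOC)cc2OCOC)c1OCOC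
F6 | step 25 | 8-(core)-5,7-dihydroxy-2-Ar2-3-(3-methylbut-2-enyl)chromen-4-one (C7 carbinol as TBS ether) | CC(C)=CCc1c(OCOC)ccc(C(O[Si](C)(C)C(C)(C)C)[C@H]2C(c3c(O)cc(O)c4c(=O)c(CC=C(C)C)c(-c5ccc(OCOC)cc5OCOC)oc34)=C[C@@H](C)C[C@@H]2c2ccc(OCOC)cc2OCOC)c1OCOC
F7 | step 25 | 5,7-dihydroxyflavone with free C7 carbinol (six MOM ethers) | CC(C)=CCc1c(OCOC)ccc(C(O)[C@H]2C(c3c(O)cc(O)c4c(=O)c(CC=C(C)C)c(-c5ccc(OCOC)cc5OCOC)oc34)=C[C@@H](C)C[C@@H]2c2ccc(OCOC)cc2OCOC)c1OCOC
F8 | step 25 | 5,7-dihydroxyflavone C7 ketone (six MOM ethers) | CC(C)=CCc1c(OCOC)ccc(C(=O)[C@H]2C(c3c(O)cc(O)c4c(=O)c(CC=C(C)C)c(-c5ccc(OCOC)cc5OCOC)oc34)=C[C@@H](C)C[C@@H]2c2ccc(OCOC)cc2OCOC)c1OCOC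
F9 | step 8 | (3S,5S)-3-Ar2-5-methyl-1-(trimethylsilyloxy)cyclohexene | C[Si](C)(C)OC1=C[C@@H](c2ccc(OCOC)cc2OCOC)C[C@H](C)C1
A1 | alternative 1 | (2S,3S,5S)-2-[Ar1-CH(OH)]-3-Ar2-5-methylcyclohexanone (identical with 16) | CC(C)=CCc1c(OCOC)ccc(C(O)[C@H]2C(=O)C[C@@H](C)C[C@@H]2c2ccc(OCOC)cc2OCOC)c1OCOC
A2 | alternative 1 | 5,7-bis(methoxymethoxy)-2-Ar2-3-(3-methylbut-2-enyl)-8-(4,4,5,5-tetramethyl-1,3,2-dioxaborolan-2-yl)chromen-4-one | CC(C)=CCc1c(-c2ccc(OCOC)cc2OCOC)oc2c(B3OC(C)(C)C(C)(C)O3)c(OCOC)cc(OCOC)c2c1=O
A3 | alternative 2 | 1-Ar1-butane-1,3-dione | CC(C)=CCc1c(OCOC)ccc(C(=O)CC(C)=O)c1OCOC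
A4 | alternative 2 | (E)-3-Ar2-prop-2-enal | COCOc1ccc(/C=C/C=O)c(OCOC)c1
A5 | alternative 2 | trans-6-(Ar1-carbonyl)-5-Ar2-cyclohex-2-enone | CC(C)=CCc1c(OCOC)ccc(C(=O)[C@H]2C(=O)C=CC[C@@H]2c2ccc(OCOC)cc2OCOC)c1OCOC
A6 | alternative 3 | cyclohexenyl ethynyl ketone bearing the MOM-protected flavone on C2 and Ar2 on C6 | C#CC(=O)[C@H]2C(c3c(OCOC)cc(OCOC)c4c(=O)c(CC=C(C)C)c(-c5ccc(OCOC)cc5OCOC)oc34)=C[C@@H](C)C[C@@H]2c2ccc(OCOC)cc2OCOC
A7 | alternative 3 | 1-methoxy-2-(3-methylbut-2-enyl)-1,3-bis(trimethylsilyloxy)buta-1,3-diene | C=C(O[Si](C)(C)C)C(CC=C(C)C)=C(OC)O[Si](C)(C)C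
A8 | alternative 3 | target with free aroyl-ring hydroxyls and MOM ethers on the flavone and the C6 aryl group | CC(C)=CCc1c(O)ccc(C(=O)[C@H]2C(c3c(OCOC)cc(OCOC)c4c(=O)c(CC=C(C)C)c(-c5ccc(OCOC)cc5OCOC)oc34)=C[C@@H](C)C[C@@H]2c2ccc(OCOC)cc2OCOC)c1O
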